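**Retrosynthetic overview**

- Feature: the only ring, cyclopentane C8–C9–C10–C11–C12 with trans chains at C8 and C12, is cut into C10–C13 (a succinaldehyde unit) and C8–C9 (the two alkene carbons of a nitroalkene that already holds C1–C7, with the C6 ketone masked as a dioxolane).
- Ring formation: an aminocatalytic Michael addition forms C8–C12, then a Henry closure forms C9–C10.
- After the ring: C13=C14 by Horner–Wadsworth–Emmons olefination and C15 by oxazaborolidine reduction. The 9-nitro/10-hydroxy pair becomes the C9 ketone with a C10=C11 alkene, O-11 enters by α-epoxidation and reductive opening, and C9 is reduced from the β face.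
- Last disconnection: methyl ester and C6 dioxolane, removed only when C9 is an alcohol, so that no 6,9-diketone ever exists.
- Building blocks: the nitroalkene from methyl adipoyl chloride (allylation, ketalisation, ozonolysis, Henry addition, dehydration); succinaldehyde from 2,5-dimethoxytetrahydrofuran.

Key step: step 7

Assumptions and conventions: locants C1–C20 are prostanoid numbering; α is the ring face that carries the C8 chain, β the face that carries the C12 chain. The Henry closure is taken to give mainly the all-trans 9β-nitro-10α-hydroxy isomer, which is the one drawn for 15, 17 and 18; other C9/C10 isomers would be carried along, because both centres become sp2 in steps 10 and 11. Target 26 equilibrates in solution with its 6,9-hemiketal; the open hydroxy ketone is the form drawn.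

**Step 1**
Reactants: 1 methyl 6-chloro-6-oxohexanoate; 2 allyltrimethylsilane
Product: 3 methyl 6-oxonon-8-enoate
Conditions: AlCl3 (2.2 equiv), CH2Cl2, −78 °C; cold aq. NH4Cl quench
Reagents that add atoms: none
Why: Friedel–Crafts-type acylation of an allylsilane (Hosomi–Sakurai acylation), in which the AlCl3-activated acid chloride is attacked by the γ-carbon of 2 and the β-silyl cation loses Me3SiCl, should give the β,γ-unsaturated ketone at −78 °C, where the methyl ester is inert and a cold non-basic quench keeps the alkene out of conjugation.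

**Step 2**
Reactants: 3 methyl 6-oxonon-8-enoate
Product: 4 methyl 5-[2-(prop-2-enyl)-1,3-dioxolan-2-yl]pentanoate
Conditions: Me3SiOCH2CH2OSiMe3 (1.5 equiv), Me3SiOSO2CF3 (5 mol %), CH2Cl2, −78 → −20 °C; pyridine quench
Reagents that add atoms: 1,2-bis(trimethylsilyloxy)ethane, C[Si](C)(C)OCCO[Si](C)(C)C
Why: Noyori ketalisation runs cold and aprotic, so the β,γ-alkene should not move into conjugation and the methyl ester should not be transesterified, the driving force being formation of the Si–O–Si bond.

**Step 3**
Reactants: 4 methyl 5-[2-(prop-2-enyl)-1,3-dioxolan-2-yl]pentanoate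
Product: 6 methyl 5-[2-(2-oxoethyl)-1,3-dioxolan-2-yl]pentanoate, via ozonide 5 (not isolated)
Conditions: O3, CH2Cl2, −78 °C; then PPh3, −78 °C → rt
Reagents that add atoms: ozone, [O-][O+]=O
Why: Ozonolysis (Criegee mechanism) with reductive work-up cleaves the only alkene to the C8 aldehyde, while the ketal carbon has no C–H bond for ozone to oxidise and the ester is inert.

**Step 4**
Reactants: 6 methyl 5-[2-(2-oxoethyl)-1,3-dioxolan-2-yl]pentanoate; 7 nitromethane
Product: 8 methyl 5-[2-(2-hydroxy-3-nitropropyl)-1,3-dioxolan-2-yl]pentanoate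
Conditions: MeNO2 (10 equiv), KOC(CH3)3 (10 mol %), THF/(CH3)3COH 1:1, 0 °C
Reagents that add atoms: none
Why: Henry (nitroaldol) addition of the nitromethane anion to the unhindered aldehyde; the cold medium and the excess of nitromethane keep the base as nitronate, so enolisation of the β-ketal aldehyde with opening of the dioxolane should not compete, and the new carbinol centre (racemic) is removed in step 5.

**Step 5**
Reactants: 8 methyl 5-[2-(2-hydroxy-3-nitropropyl)-1,3-dioxolan-2-yl]pentanoate
Product: 10 methyl 5-[2-[(E)-3-nitroprop-2-enyl]-1,3-dioxolan-2-yl]pentanoate, via nitro mesylate 9 (not isolated)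
Conditions: CH3SO2Cl (1.2 equiv), Et3N (2.5 equiv), CH2Cl2, −20 → 0 °C; cold dilute acid quench
Reagents that add atoms: methanesulfonyl chloride, CS(=O)(=O)Cl (mesyl group of intermediate 9 only, lost again in the elimination)
Why: Mesylation followed by E1cB elimination through the nitronate gives the conjugated nitroalkene, for which the (E) isomer is strongly preferred, and the cold acidic quench limits amine deprotonation at C7.

**Step 6**
Reactants: 11 2,5-dimethoxytetrahydrofuran
Product: 12 succinaldehyde
Conditions: H2O, 90 °C, then distil off MeOH; CH2Cl2 extraction, vacuum distillation, used at once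
Reagents that add atoms: water, O
Why: Hydrolysis of the cyclic bis-acetal in hot water, driven by removal of methanol, gives the dialdehyde, which is distilled and used fresh because it oligomerises on standing.

**Step 7**
Reactants: 12 succinaldehyde; 10 methyl 5-[2-[(E)-3-nitroprop-2-enyl]-1,3-dioxolan-2-yl]pentanoate
Product: 15 methyl 5-(2-{[(1R,2S,3S,5S)-5-formyl-3-hydroxy-2-nitrocyclopentyl]methyl}-1,3-dioxolan-2-yl)pentanoate, via Michael adduct 13 (not isolated), via cis aldehyde 14 (not isolated)
Conditions: 12 (2 equiv), (S)-2-[diphenyl(trimethylsilyloxy)methyl]pyrrolidine (10 mol %), 4-nitrophenol (10 mol %), MeCN, rt; then i-Pr2NEt (1 equiv), 0 °C → rt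
Reagents that add atoms: none
Why: The secondary amine condenses with one formyl group of 12 to an (E)-enamine whose face next to the CPh2OSiMe3 group is blocked, so C12 adds to C8 of nitroalkene 10 through the open synclinal transition state of the diarylprolinol silyl ether-catalysed aldehyde–nitroalkene Michael reaction (the closest known reaction type, also known with succinaldehyde as donor), which should fix C8 as R and give syn adduct 13. Diisopropylethylamine then forms the C9 nitronate, which attacks the remaining C10 formyl group in a 5-exo-trig intramolecular Henry reaction and closes the cyclopentane C8–C9–C10–C11–C12, the only ring of the target. The syn adduct should close first to the 8,12-cis aldehyde 14, whose enolisable C12 the same base equilibrates to the more stable 8,12-trans aldehyde 15; C8 is therefore under catalyst control and C12 under thermodynamic control relayed from C8. C9 and C10 form under substrate control as a mixture (mainly all-trans expected) and need no control, because both are erased in steps 10 and 11. The step needs enamine formation from the dialdehyde without self-aldol and a nitroalkene that is not deprotonated at C7: the excess of fresh 12, the weakly acidic 4-nitrophenol co-catalyst and the absence of tertiary amine until 10 is consumed should secure this. The nitronate can only close the five-membered ring, since attack on the C13 formyl group would give a cyclobutane.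

**Step 8**
Reactants: 15 methyl 5-(2-{[(1R,2S,3S,5S)-5-formyl-3-hydroxy-2-nitrocyclopentyl]methyl}-1,3-dioxolan-2-yl)pentanoate; 16 dimethyl (2-oxoheptyl)phosphonate
Product: 17 methyl (13E)-6,6-(ethylenedioxy)-10α-hydroxy-9β-nitro-15-oxoprost-13-en-1-oate
Conditions: LiCl, i-Pr2NEt, MeCN, 0 °C → rt (15 used crude)
Reagents that add atoms: none
Why: Horner–Wadsworth–Emmons olefination under Masamune–Roush conditions generates the stabilised β-ketophosphonate anion without strong base, so the nitro alcohol and the C12 centre should be tolerated, and the stabilised reagent gives the (E)-enone.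

**Step 9**
Reactants: 17 methyl (13E)-6,6-(ethylenedioxy)-10α-hydroxy-9β-nitro-15-oxoprost-13-en-1-oate
Product: 18 methyl (13E,15S)-6,6-(ethylenedioxy)-10α,15-dihydroxy-9β-nitroprost-13-en-1-oate
Conditions: (R)-1-methyl-3,3-diphenyltetrahydro-1H,3H-pyrrolo[1,2-c][1,3,2]oxazaborole (20 mol %), catecholborane (3 equiv), toluene/CH2Cl2, −78 °C; MeOH quench
Reagents that add atoms: none
Why: Corey–Bakshi–Shibata reduction, in which the (R)-oxazaborolidine binds the ketone with the alkenyl group as the large substituent and delivers hydride to the face that gives the 15S allylic alcohol (catalyst control), with 1,2-reduction favoured and nitro, ester and ketal untouched at −78 °C.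

**Step 10**
Reactants: 18 methyl (13E,15S)-6,6-(ethylenedioxy)-10α,15-dihydroxy-9β-nitroprost-13-en-1-oate
Product: 19 methyl (13E,15S)-6,6-(ethylenedioxy)-15-hydroxy-9-nitroprosta-9,13-dien-1-oate
Conditions: acidic Al2O3, ClCH2CH2Cl, 60 °C
Reagents that add atoms: none
Why: Surface-mediated dehydration of a β-nitro alcohol (E1cB-type β-elimination) removes the C10 hydroxyl and the acidic C9 hydrogen whatever the C9/C10 configuration, and does not activate the allylic C15 alcohol as a sulfonylation–elimination would.

**Step 11**
Reactants: 19 methyl (13E,15S)-6,6-(ethylenedioxy)-15-hydroxy-9-nitroprosta-9,13-dien-1-oate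
Product: 21 methyl (13E,15S)-6,6-(ethylenedioxy)-15-hydroxy-9-oxoprosta-10,13-dien-1-oate, via allylic nitro isomer 20 (not isolated)
Conditions: 1,4-diazabicyclo[2.2.2]octane (2 equiv), O2 (1 atm), MeCN, 0 °C → rt
Reagents that add atoms: dioxygen, O=O
Why: Base-mediated aerobic Nef reaction, in which the amine removes the γ-hydrogen at C11 to a dienyl nitronate in equilibrium with allylic nitro compound 20, and oxygenation at C9 with loss of nitrite gives the C9 ketone conjugated with the C10=C11 alkene, C8 and C12 keeping the more stable trans arrangement.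

**Step 12**
Reactants: 21 methyl (13E,15S)-6,6-(ethylenedioxy)-15-hydroxy-9-oxoprosta-10,13-dien-1-oate
Product: 22 methyl (13E,15S)-10α,11α-epoxy-6,6-(ethylenedioxy)-15-hydroxy-9-oxoprost-13-en-1-oate
Conditions: 30% aq. H2O2, NaOH (0.3 equiv), MeOH, −40 °C
Reagents that add atoms: hydrogen peroxide, OO
Why: Weitz–Scheffer nucleophilic epoxidation, in which hydroperoxide adds to C11 of the cyclopentenone from the α face, anti to the adjacent β-oriented C12 chain (substrate control), and the enolate closes the 10α,11α-epoxide, while the unactivated C13=C14 alkene does not react with the nucleophilic oxidant.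

**Step 13**
Reactants: 22 methyl (13E,15S)-10α,11α-epoxy-6,6-(ethylenedioxy)-15-hydroxy-9-oxoprost-13-en-1-oate
Product: 23 methyl (11R,13E,15S)-6,6-(ethylenedioxy)-11,15-dihydroxy-9-oxoprost-13-en-1-oate
Conditions: Zn dust, NH4Cl, MeOH/H2O, 0 °C → rt
Reagents that add atoms: none
Why: Reductive opening of an α,β-epoxy ketone by zinc cleaves only the C10–O bond through the zinc enolate, so the 11α configuration from step 12 is kept, and the nearly neutral medium should avoid dehydration of the β-hydroxy ketone.

**Step 14**
Reactants: 23 methyl (11R,13E,15S)-6,6-(ethylenedioxy)-11,15-dihydroxy-9-oxoprost-13-en-1-oate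
Product: 24 methyl (9S,11R,13E,15S)-6,6-(ethylenedioxy)-9,11,15-trihydroxyprost-13-en-1-oate
Conditions: LiBH(s-Bu)3 (4 equiv), THF, −78 °C; aq. NH4Cl
Reagents that add atoms: none
Why: Substrate-controlled ketone reduction with the bulky tri-sec-butylborohydride, which should approach C9 from the β face, opposite the adjacent α-oriented C8 chain and the C11 oxygen, to give the 9α (9S) alcohol; the excess covers the two free hydroxyls and the ester is inert at −78 °C.

**Step 15**
Reactants: 24 methyl (9S,11R,13E,15S)-6,6-(ethylenedioxy)-9,11,15-trihydroxyprost-13-en-1-oate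
Product: 26 6-keto-prostaglandin F1alpha, via dioxolane acid 25 (not isolated)
Conditions: LiOH·H2O, THF/H2O, 0 °C → rt; then AcOH/H2O (to about 3:1:1 AcOH/H2O/THF), 40 °C
Reagents that add atoms: lithium hydroxide, [Li+].[OH-]; water, O
Why: Saponification of the methyl ester followed by acid-catalysed ketal hydrolysis, in which the 9α-hydroxyl can trap the C6 oxocarbenium ion as a cyclic mixed ketal and so speed the loss of ethylene glycol, releases the ketone only after C9 has been reduced, in an aqueous acetic acid medium that the allylic C15 alcohol of prostaglandins tolerates.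

**Compound list**

1 | methyl 6-chloro-6-oxohexanoate (methyl adipoyl chloride) | COC(=O)CCCCC(=O)Cl | starting material
2 | allyltrimethylsilane | C=CC[Si](C)(C)C | starting material
3 | methyl 6-oxonon-8-enoate | COC(=O)CCCCC(=O)CC=C | intermediate
4 | methyl 5-[2-(prop-2-enyl)-1,3-dioxolan-2-yl]pentanoate | COC(=O)CCCCC1(CC=C)OCCO1 | intermediate
5 | methyl 5-[2-(1,2,4-trioxolan-3-ylmethyl)-1,3-dioxolan-2-yl]pentanoate (secondary ozonide) | COC(=O)CCCCC1(CC2OCOO2)OCCO1 | intermediate
6 | methyl 5-[2-(2-oxoethyl)-1,3-dioxolan-2-yl]pentanoate | COC(=O)CCCCC1(CC=O)OCCO1 | intermediate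
7 | nitromethane | C[N+](=O)[O-] | starting material
8 | methyl 5-[2-(2-hydroxy-3-nitropropyl)-1,3-dioxolan-2-yl]pentanoate (racemic) | COC(=O)CCCCC1(CC(O)C[N+](=O)[O-])OCCO1 | intermediate
9 | methyl 5-[2-(2-methylsulfonyloxy-3-nitropropyl)-1,3-dioxolan-2-yl]pentanoate | COC(=O)CCCCC1(CC(OS(C)(=O)=O)C[N+](=O)[O-])OCCO1 | intermediate
10 | methyl 5-[2-[(E)-3-nitroprop-2-enyl]-1,3-dioxolan-2-yl]pentanoate | COC(=O)CCCCC1(C/C=C/[N+](=O)[O-])OCCO1 | intermediate
11 | 2,5-dimethoxytetrahydrofuran (cis/trans mixture) | COC1CCC(OC)O1 | starting material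
12 | succinaldehyde (butanedial) | O=CCCC=O | intermediate
13 | methyl 5-{2-[(2R,3R)-3-formyl-2-(nitromethyl)-6-oxohexyl]-1,3-dioxolan-2-yl}pentanoate (syn Michael adduct) | O=C[C@H](CCC=O)[C@H](C[N+](=O)[O-])CC1(CCCCC(=O)OC)OCCO1 | intermediate
14 | methyl 5-(2-{[(1R,5R)-5-formyl-3-hydroxy-2-nitrocyclopentyl]methyl}-1,3-dioxolan-2-yl)pentanoate (8,12-cis; C9/C10 mixture) | O=C[C@@H]1CC(O)C([N+](=O)[O-])[C@@H]1CC2(CCCCC(=O)OC)OCCO2 | intermediate
15 | methyl 5-(2-{[(1R,2S,3S,5S)-5-formyl-3-hydroxy-2-nitrocyclopentyl]methyl}-1,3-dioxolan-2-yl)pentanoate (all-trans: C8 chain α, 9-NO2 β, 10-OH α, 12-CHO β) | O=C[C@H]1C[C@H](O)[C@@H]([N+](=O)[O-])[C@@H]1CC2(CCCCC(=O)OC)OCCO2 | intermediate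
16 | dimethyl (2-oxoheptyl)phosphonate | CCCCCC(=O)CP(=O)(OC)OC | starting material
17 | methyl (13E)-6,6-(ethylenedioxy)-10α-hydroxy-9β-nitro-15-oxoprost-13-en-1-oate (8-chain α, 12-chain β) | CCCCCC(=O)/C=C/[C@H]1C[C@H](O)[C@@H]([N+](=O)[O-])[C@@H]1CC2(CCCCC(=O)OC)OCCO2 | intermediate
18 | methyl (13E,15S)-6,6-(ethylenedioxy)-10α,15-dihydroxy-9β-nitroprost-13-en-1-oate | CCCCC[C@H](O)/C=C/[C@H]1C[C@H](O)[C@@H]([N+](=O)[O-])[C@@H]1CC2(CCCCC(=O)OC)OCCO2 | intermediate
19 | methyl (13E,15S)-6,6-(ethylenedioxy)-15-hydroxy-9-nitroprosta-9,13-dien-1-oate | CCCCC[C@H](O)/C=C/[C@H]1CC=C([N+](=O)[O-])[C@@H]1CC2(CCCCC(=O)OC)OCCO2 | intermediate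
20 | methyl (13E,15S)-6,6-(ethylenedioxy)-15-hydroxy-9-nitroprosta-10,13-dien-1-oate (C9 epimers) | CCCCC[C@H](O)/C=C/[C@H]1C=CC([N+](=O)[O-])[C@@H]1CC2(CCCCC(=O)OC)OCCO2 | intermediate
21 | methyl (13E,15S)-6,6-(ethylenedioxy)-15-hydroxy-9-oxoprosta-10,13-dien-1-oate (8-chain α, 12-chain β) | CCCCC[C@H](O)/C=C/[C@H]1C=CC(=O)[C@@H]1CC2(CCCCC(=O)OC)OCCO2 | intermediate
22 | methyl (13E,15S)-10α,11α-epoxy-6,6-(ethylenedioxy)-15-hydroxy-9-oxoprost-13-en-1-oate | CCCCC[C@H](O)/C=C/[C@H]1[C@@H]2O[C@@H]2C(=O)[C@@H]1CC3(CCCCC(=O)OC)OCCO3 | intermediate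
23 | methyl (11R,13E,15S)-6,6-(ethylenedioxy)-11,15-dihydroxy-9-oxoprost-13-en-1-oate | CCCCC[C@H](O)/C=C/[C@H]1[C@H](O)CC(=O)[C@@H]1CC2(CCCCC(=O)OC)OCCO2 | intermediate
24 | methyl (9S,11R,13E,15S)-6,6-(ethylenedioxy)-9,11,15-trihydroxyprost-13-en-1-oate | CCCCC[C@H](O)/C=C/[C@H]1[C@H](O)C[C@H](O)[C@@H]1CC2(CCCCC(=O)OC)OCCO2 | intermediate
25 | (9S,11R,13E,15S)-6,6-(ethylenedioxy)-9,11,15-trihydroxyprost-13-en-1-oic acid | CCCCC[C@H](O)/C=C/[C@H]1[C@H](O)C[C@H](O)[C@@H]1CC2(CCCCC(=O)O)OCCO2 | intermediate
26 | 6-keto-prostaglandin F1alpha, (9S,11R,13E,15S)-9,11,15-trihydroxy-6-oxoprost-13-en-1-oic acid | CCCCC[C@H](O)/C=C/[C@@H]1[C@@H](CC(=O)CCCCC(=O)O)[C@@H](O)C[C@H]1O | target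

**Step count**

Total: 15 steps. Longest linear sequence: 14 steps (steps 1–5 and 7–15); step 6 is the one-step side branch.

**Steps most likely to fail**

Step 7. Oligomerisation and self-aldol condensation of succinaldehyde under the amine catalyst may outrun the Michael addition, or the nitroalkene may be lost by deprotonation at C7 before it is consumed. The fallback separates the two bond formations and carries the second aldehyde as an alkene. Starting from nitroalkene 10, the same (S)-diarylprolinol silyl ether catalyses the Michael addition of commercial pent-4-enal, a robust mono-aldehyde donor, which should give the syn adduct methyl 5-{2-[(2R,3R)-3-formyl-2-(nitromethyl)hex-5-enyl]-1,3-dioxolan-2-yl}pentanoate F1. Ozonolysis of its terminal alkene (O3, CH2Cl2, −78 °C, then PPh3) would release the C10 aldehyde, that is dialdehyde 13, which is treated at once with i-Pr2NEt to close and equilibrate to 15, where the route is rejoined.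

Step 11. Over-oxidation by O2, incomplete oxygenation, or base-induced migration of the C10=C11 double bond toward C12 once the enone exists may erode the product. The fallback is a reductive instead of an oxidative Nef reaction. From nitroalkene 19, i-Pr2NEt in MeCN under argon would shift the double bond to allylic nitro compound 20, now isolated. NaOCH3 in MeOH at 0 °C converts it into the sodium salt of the C9 nitronate F2, and buffered aqueous TiCl3 (NH4OAc, pH about 5 to 6, McMurry conditions, which tolerate ketals) reduces the nitronate to the conjugated imine, whose hydrolysis gives enone 21, where the route is rejoined.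

Step 12. Poor facial selectivity of the hydroperoxide addition (β-epoxide, leading to 11-epi material) or base-mediated isomerisation of the enone may occur. The fallback brings in the C11 oxygen through boron. From enone 21, copper-catalysed conjugate borylation (B2pin2, CuCl, NaOC(CH3)3, 1,2-bis(diphenylphosphino)benzene, MeOH, THF, rt) should deliver the bulky boryl–copper reagent to C11 anti to the C12 chain and give the 11α-boryl ketone methyl (13E,15S)-6,6-(ethylenedioxy)-15-hydroxy-9-oxo-11α-(4,4,5,5-tetramethyl-1,3,2-dioxaborolan-2-yl)prost-13-en-1-oate F3. Oxidation with NaBO3·4H2O in THF/H2O replaces boron by hydroxyl with retention and gives β-hydroxy ketone 23 directly, so that epoxide 22 and step 13 are bypassed.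

**Further compounds**

F1 | step 7 | methyl 5-{2-[(2R,3R)-3-formyl-2-(nitromethyl)hex-5-enyl]-1,3-dioxolan-2-yl}pentanoate | O=C[C@H](CC=C)[C@H](C[N+](=O)[O-])CC1(CCCCC(=O)OC)OCCO1
F2 | step 11 | sodium salt of the C9 nitronate of methyl (13E,15S)-6,6-(ethylenedioxy)-15-hydroxy-9-nitroprosta-10,13-dien-1-oate | CCCCC[C@H](O)/C=C/[C@H]1C=CC(=[N+]([O-])[O-])[C@@H]1CC2(CCCCC(=O)OC)OCCO2.[Na+]
F3 | step 12 | methyl (13E,15S)-6,6-(ethylenedioxy)-15-hydroxy-9-oxo-11α-(4,4,5,5-tetramethyl-1,3,2-dioxaborolan-2-yl)prost-13-en-1-oate | CCCCC[C@H](O)/C=C/[C@H]1[C@H](B2OC(C)(C)C(C)(C)O2)CC(=O)[C@@H]1CC3(CCCCC(=O)OC)OCCO3
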